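## Retrosynthetic overview

- The target comes from a 15-hydroxy-germacra-1(10),4,11(13)-trien-12,8-olide by C15 acylation with (R)-3-chloro-2-hydroxy-2-methylpropanoic acid, then late SeO2 hydroxylation of C14, which also turns the 1(10)-olefin ring-cis.
- The ten-membered ring is closed at C6–C7, the farnesyl C1→C10 bond of germacrene A. A C6 allyl-cation equivalent (allylic acetate/Pd) is captured by C7 of the C7=C11 olefin with loss of an electrofuge from C13 (Bu3Sn in place of H+); this also creates the 11(13)-methylene and the C7 stereocentre.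
- The nucleophilic end is a (5S)-3-(stannylmethyl)butenolide: C8–O is acylated by the C12 acid unit and C7=C11 is closed by RCM. C8 comes from (S)-epichlorohydrin.
- The open chain comes from a B-alkyl Suzuki union (C1–C2) of a (Z)-dienyl acetate (ynoate + vinylcopper, fixes C15 cis to C6) with an (E)-vinyl iodide (alkyne carboalumination, places C14).
- Ring order: butenolide first, then the carbocycle in the C6–C7 closure.

Assumption: positions use germacrane numbering (lactone C12(=O)–O–C8, C13 = exocyclic CH2, C14 on C10, C15 on C4); the SMILES is read as the 7,8-trans-fused (7R,8S) lactone with C15 cis to C6 and C14 trans to C2.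

## Route

Step 1
Reactants: 1 tert-butyldimethyl(prop-2-yn-1-yloxy)silane
Product: 3 methyl 4-[(tert-butyldimethylsilyl)oxy]but-2-ynoate, via lithium acetylide 2 (not isolated)
Conditions: n-BuLi, THF, −78 °C; then ClCO2Me, −78 → 0 °C
Reagents that add atoms: methyl chloroformate COC(=O)Cl; n-butyllithium [Li]CCCC (Li stays in 2 only)
Why: C-acylation of a lithium acetylide by a chloroformate gives the ynoate whose ester carbon becomes C6 and whose CH2OTBS becomes C15.

Step 2
Reactants: 3 methyl 4-[(tert-butyldimethylsilyl)oxy]but-2-ynoate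
Product: 5 methyl (2Z)-3-{[(tert-butyldimethylsilyl)oxy]methyl}penta-2,4-dienoate, via alkenylcopper adduct 4 (not isolated)
Conditions: CH2=CHMgBr, CuI (1.2 equiv each), THF, −78 °C; then sat. aq NH4Cl at −78 °C
Reagents that add atoms: vinylmagnesium bromide C=C[Mg]Br; copper(I) iodide [Cu]I (Cu stays in 4 only)
Why: syn-carbocupration (conjugate addition) of vinylcopper to the ynoate, protonated cold with retention, puts CH2OTBS (C15) cis to the ester carbon (C6) and the vinyl group (C3–C2) trans to it.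

Step 3
Reactants: 5 methyl (2Z)-3-{[(tert-butyldimethylsilyl)oxy]methyl}penta-2,4-dienoate
Product: 7 (2Z)-3-{[(tert-butyldimethylsilyl)oxy]methyl}penta-2,4-dien-1-yl acetate, via aluminium alkoxide 6 (not isolated)
Conditions: DIBAL-H (2.2 equiv), CH2Cl2, −78 °C; then Ac2O (excess), pyridine, DMAP, −78 → 0 °C
Reagents that add atoms: acetic anhydride CC(=O)OC(C)=O; diisobutylaluminium hydride CC(C)C[AlH]CC(C)C (Al stays in 6 only)
Why: 1,2-reduction of the enoate to the allylic aluminium alkoxide and in-situ O-acetylation (reductive acetylation) leave the olefin geometry untouched and install the C6 leaving group.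

Step 4
Reactants: 8 (S)-epichlorohydrin
Product: 9 (2S)-1-chloropent-4-yn-2-ol
Conditions: HC≡CH, n-BuLi, THF, −78 °C; BF3·OEt2 (promoter), then 8, −78 °C; aq NH4Cl
Reagents that add atoms: acetylene C#C
Why: BF3-promoted opening of the epoxide at its CH2 terminus by lithium acetylide (Yamaguchi-type alkynylation) does not touch the C–O stereocentre, which becomes C8.

Step 5
Reactants: 9 (2S)-1-chloropent-4-yn-2-ol
Product: 11 (3S)-hex-1-en-5-yn-3-ol, via epoxide 10 (not isolated)
Conditions: Me3S+ I− (4 equiv), n-BuLi (4 equiv), THF, −10 °C → rt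
Reagents that add atoms: trimethylsulfonium iodide C[S+](C)C.[I-] (supplies one CH2)
Why: base closes the chlorohydrin to the terminal epoxide, and dimethylsulfonium methylide opens it at CH2 and eliminates Me2S to give the one-carbon-homologated allylic alcohol (epoxide-to-allylic-alcohol methylenation); the C–O bond of the stereocentre is never broken.

Step 6
Reactants: 11 (3S)-hex-1-en-5-yn-3-ol
Product: 13 (3S,5E)-6-iodo-5-methylhexa-1,5-dien-3-ol, via alkenylalane 12 (not isolated)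
Conditions: Me3Al (3 equiv), Cp2ZrCl2 (0.25 equiv), CH2Cl2, 0 °C → rt; then I2, THF, −30 °C
Reagents that add atoms: trimethylaluminium C[Al](C)C; iodine II
Why: Negishi Zr-catalysed syn-carboalumination of the terminal alkyne (methyl to the internal carbon) and iodinolysis with retention give the (E)-iodide, so that C9 and the future C2 are trans.

Step 7
Reactants: 7 (2Z)-3-{[(tert-butyldimethylsilyl)oxy]methyl}penta-2,4-dien-1-yl acetate; 13 (3S,5E)-6-iodo-5-methylhexa-1,5-dien-3-ol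
Product: 15 (2Z,6E,9S)-3-{[(tert-butyldimethylsilyl)oxy]methyl}-9-hydroxy-7-methylundeca-2,6,10-trien-1-yl acetate, via B-alkyl-9-BBN 14 (not isolated)
Conditions: 7, 9-BBN, THF, 0 °C → rt; then 13, Pd(dppf)Cl2 (5 mol%), AsPh3, aq K3PO4, DMF, rt
Reagents that add atoms: 9-borabicyclo[3.3.1]nonane B1C2CCCC1CCC2 (boron stays in 14 only)
Why: 9-BBN adds only to the monosubstituted vinyl group of the diene (boron at C2), and B-alkyl Suzuki–Miyaura coupling with the vinyl iodide keeps both olefin geometries; at rt oxidative addition of the vinyl iodide outruns ionisation of the primary allylic acetate.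

Step 8
Reactants: 15 (2Z,6E,9S)-3-{[(tert-butyldimethylsilyl)oxy]methyl}-9-hydroxy-7-methylundeca-2,6,10-trien-1-yl acetate
Product: 16 (3S,5E,9Z)-11-acetoxy-9-{[(tert-butyldimethylsilyl)oxy]methyl}-5-methylundeca-1,5,9-trien-3-yl 2-(bromomethyl)prop-2-enoate
Conditions: 2-(bromomethyl)acrylic acid, DIC, DMAP (10 mol%), CH2Cl2, 0 °C
Reagents that add atoms: 2-(bromomethyl)prop-2-enoic acid OC(=O)C(=C)CBr
Why: Steglich esterification of the C8 hydroxyl with the C11–C13 acid unit forms the lactone C–O bond without touching the stereocentre.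

Step 9
Reactants: 16 (3S,5E,9Z)-11-acetoxy-9-{[(tert-butyldimethylsilyl)oxy]methyl}-5-methylundeca-1,5,9-trien-3-yl 2-(bromomethyl)prop-2-enoate
Product: 17 (2Z,6E)-8-[(2S)-4-(bromomethyl)-5-oxo-2,5-dihydrofuran-2-yl]-3-{[(tert-butyldimethylsilyl)oxy]methyl}-7-methylocta-2,6-dien-1-yl acetate
Conditions: Grubbs II (5 mol%), CH2Cl2 (5 mM), 40 °C
Reagents that add atoms: none
Why: ring-closing metathesis between the C7 vinyl group and the acrylate CH2 gives the butenolide; the two trisubstituted olefins are inert to the catalyst.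

Step 10
Reactants: 17 (2Z,6E)-8-[(2S)-4-(bromomethyl)-5-oxo-2,5-dihydrofuran-2-yl]-3-{[(tert-butyldimethylsilyl)oxy]methyl}-7-methylocta-2,6-dien-1-yl acetate
Product: 18 (2Z,6E)-3-{[(tert-butyldimethylsilyl)oxy]methyl}-7-methyl-8-{(2S)-5-oxo-4-[(tributylstannyl)methyl]-2,5-dihydrofuran-2-yl}octa-2,6-dien-1-yl acetate
Conditions: Bu3SnCl, Zn dust, THF/sat. aq NH4Cl, 0 °C
Reagents that add atoms: tributyltin chloride CCCC[Sn](Cl)(CCCC)CCCC
Why: Barbier-type reductive stannylation: zinc inserts only into the activated allylic bromide (the allylic acetate is inert) and the allylzinc is trapped by Bu3SnCl at the primary carbon C13, keeping the conjugated butenolide.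

Step 11
Reactants: 18 (2Z,6E)-3-{[(tert-butyldimethylsilyl)oxy]methyl}-7-methyl-8-{(2S)-5-oxo-4-[(tributylstannyl)methyl]-2,5-dihydrofuran-2-yl}octa-2,6-dien-1-yl acetate
Product: 19 (3aR,5Z,9E,11aS)-6-{[(tert-butyldimethylsilyl)oxy]methyl}-10-methyl-3-methylidene-3a,4,7,8,11,11a-hexahydrocyclodeca[b]furan-2(3H)-one
Conditions: Pd2(dba)3·CHCl3 (5 mol%), P(2-furyl)3 (20 mol%), DMF, 50 °C, syringe-pump addition to 1 mM
Reagents that add atoms: none
Why: Proposed new method: an intramolecular Pd(0)-catalysed allyl–allyl coupling used as the ten-membered ring closure; Pd(0) ionises the primary allylic acetate to an η3-allyl over C4–C6 whose geometry holds (syn/anti exchange would need a tertiary η1 form), the allylstannane transfers its allyl group by SE2′ so that Pd sits on C7 on the butenolide face anti to the C8–C9 bond, and reductive elimination to the unsubstituted terminus C6 gives the 7,8-trans lactone (7R) and the exocyclic C11=C13 methylene, mirroring the germacrene A cyclisation (π-allyl-Pd for the allyl cation, Bu3Sn for the proton lost from C13); the closest known reaction types are the intermolecular Pd-catalysed coupling of allylic acetates or halides with allylstannanes (bond at the less substituted terminus of the electrophile, allyl transposition in the tin partner) and Pd-catalysed allyl acetate/allylstannane cyclisations to small rings.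

Step 12
Reactants: 19 (3aR,5Z,9E,11aS)-6-{[(tert-butyldimethylsilyl)oxy]methyl}-10-methyl-3-methylidene-3a,4,7,8,11,11a-hexahydrocyclodeca[b]furan-2(3H)-one
Product: 20 (3aR,5Z,9E,11aS)-6-(hydroxymethyl)-10-methyl-3-methylidene-3a,4,7,8,11,11a-hexahydrocyclodeca[b]furan-2(3H)-one
Conditions: HF·pyridine, THF/pyridine, 0 °C → rt
Reagents that add atoms: none
Why: buffered fluoride desilylation of the primary allylic TBS ether; the non-basic conditions spare the α-methylene lactone.

Step 13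
Reactants: 21 (2R)-3-bromo-2-hydroxy-2-methylpropanoic acid
Product: 23 (2R)-3-chloro-2-hydroxy-2-methylpropanoic acid, via sodium glycidate 22 (not isolated)
Conditions: NaOH (2.1 equiv), H2O, 0 °C; then conc. HCl (excess), 0 °C → rt
Reagents that add atoms: hydrogen chloride Cl; sodium hydroxide [Na+].[OH-] (Na stays in 22 only)
Why: intramolecular Williamson closure to the 2-methylglycidate and HCl opening at the CH2 carbon exchange Br for Cl without breaking any bond at the quaternary stereocentre, so the (R) configuration is kept.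

Step 14
Reactants: 20 (3aR,5Z,9E,11aS)-6-(hydroxymethyl)-10-methyl-3-methylidene-3a,4,7,8,11,11a-hexahydrocyclodeca[b]furan-2(3H)-one; 23 (2R)-3-chloro-2-hydroxy-2-methylpropanoic acid
Product: 24 [(3aR,5Z,9E,11aS)-10-methyl-3-methylidene-2-oxo-2,3,3a,4,7,8,11,11a-octahydrocyclodeca[b]furan-6-yl]methyl (2R)-3-chloro-2-hydroxy-2-methylpropanoate
Conditions: EDC·HCl, DMAP (20 mol%), CH2Cl2, 0 °C → rt
Reagents that add atoms: none
Why: Steglich esterification of the primary allylic C15 alcohol; the tertiary hydroxyl of the acid is too hindered to compete and its stereocentre is not involved.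

Step 15
Reactants: 24 [(3aR,5Z,9E,11aS)-10-methyl-3-methylidene-2-oxo-2,3,3a,4,7,8,11,11a-octahydrocyclodeca[b]furan-6-yl]methyl (2R)-3-chloro-2-hydroxy-2-methylpropanoate
Product: 25 [(3aR,5Z,9E,11aS)-10-(hydroxymethyl)-3-methylidene-2-oxo-2,3,3a,4,7,8,11,11a-octahydrocyclodeca[b]furan-6-yl]methyl (2R)-3-chloro-2-hydroxy-2-methylpropanoate (target)
Conditions: SeO2 (0.3 equiv), t-BuOOH (3 equiv), CH2Cl2, 0 °C → rt
Reagents that add atoms: tert-butyl hydroperoxide CC(C)(C)OO (terminal oxygen source); selenium dioxide O=[Se]=O (catalytic oxygen carrier)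
Why: SeO2 allylic oxidation (ene reaction, then [2,3]-sigmatropic shift) attacks the only electron-rich olefin (the 4,5-olefin is deactivated by its allylic ester, C9 by the C8 lactone oxygen), and the [2,3] shift returns the double bond with CH2OH trans to C2, i.e. the 1(10)-cis (melampolide) geometry, as known for SeO2 oxidation of (1(10)E)-germacranolides.

## Compound list

1 | tert-butyldimethyl(prop-2-yn-1-yloxy)silane | C#CCO[Si](C)(C)C(C)(C)C | starting material
2 | {3-[(tert-butyldimethylsilyl)oxy]prop-1-yn-1-yl}lithium | [Li]C#CCO[Si](C)(C)C(C)(C)C | intermediate (not isolated)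
3 | methyl 4-[(tert-butyldimethylsilyl)oxy]but-2-ynoate | COC(=O)C#CCO[Si](C)(C)C(C)(C)C | intermediate
4 | methyl 2-cuprio-3-{[(tert-butyldimethylsilyl)oxy]methyl}penta-2,4-dienoate (Cu cis to vinyl) | COC(=O)/C([Cu])=C(/C=C)CO[Si](C)(C)C(C)(C)C | intermediate (not isolated)
5 | methyl (2Z)-3-{[(tert-butyldimethylsilyl)oxy]methyl}penta-2,4-dienoate | COC(=O)/C=C(/C=C)CO[Si](C)(C)C(C)(C)C | intermediate
6 | diisobutylaluminium (2Z)-3-{[(tert-butyldimethylsilyl)oxy]methyl}penta-2,4-dien-1-olate | C=C/C(CO[Si](C)(C)C(C)(C)C)=C/CO[Al](CC(C)C)CC(C)C | intermediate (not isolated)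
7 | (2Z)-3-{[(tert-butyldimethylsilyl)oxy]methyl}penta-2,4-dien-1-yl acetate | CC(=O)OC/C=C(/C=C)CO[Si](C)(C)C(C)(C)C | intermediate
8 | (S)-epichlorohydrin [(2S)-2-(chloromethyl)oxirane] | ClC[C@@H]1CO1 | starting material
9 | (2S)-1-chloropent-4-yn-2-ol | ClC[C@@H](O)CC#C | intermediate
10 | (2S)-2-(prop-2-yn-1-yl)oxirane | C#CC[C@H]1CO1 | intermediate (not isolated)
11 | (3S)-hex-1-en-5-yn-3-ol | C=C[C@@H](O)CC#C | intermediate
12 | dimethylaluminium alkoxide of (3S,5E)-6-(dimethylalumanyl)-5-methylhexa-1,5-dien-3-ol | C=C[C@@H](O[Al](C)C)C/C(C)=C/[Al](C)C | intermediate (not isolated)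
13 | (3S,5E)-6-iodo-5-methylhexa-1,5-dien-3-ol | C=C[C@@H](O)C/C(C)=C/I | intermediate
14 | (2Z)-5-(9-borabicyclo[3.3.1]nonan-9-yl)-3-{[(tert-butyldimethylsilyl)oxy]methyl}pent-2-en-1-yl acetate | CC(=O)OC/C=C(/CCB1C2CCCC1CCC2)CO[Si](C)(C)C(C)(C)C | intermediate (not isolated)
15 | (2Z,6E,9S)-3-{[(tert-butyldimethylsilyl)oxy]methyl}-9-hydroxy-7-methylundeca-2,6,10-trien-1-yl acetate | C=C[C@@H](O)C/C(C)=C/CC/C(CO[Si](C)(C)C(C)(C)C)=C/COC(C)=O | intermediate
16 | (3S,5E,9Z)-11-acetoxy-9-{[(tert-butyldimethylsilyl)oxy]methyl}-5-methylundeca-1,5,9-trien-3-yl 2-(bromomethyl)prop-2-enoate | C=C[C@@H](OC(=O)C(=C)CBr)C/C(C)=C/CC/C(CO[Si](C)(C)C(C)(C)C)=C/COC(C)=O | intermediate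
17 | (2Z,6E)-8-[(2S)-4-(bromomethyl)-5-oxo-2,5-dihydrofuran-2-yl]-3-{[(tert-butyldimethylsilyl)oxy]methyl}-7-methylocta-2,6-dien-1-yl acetate | BrCC1=C[C@H](C/C(C)=C/CC/C(CO[Si](C)(C)C(C)(C)C)=C/COC(C)=O)OC1=O | intermediate
18 | (2Z,6E)-3-{[(tert-butyldimethylsilyl)oxy]methyl}-7-methyl-8-{(2S)-5-oxo-4-[(tributylstannyl)methyl]-2,5-dihydrofuran-2-yl}octa-2,6-dien-1-yl acetate | CCCC[Sn](CCCC)(CCCC)CC1=C[C@H](C/C(C)=C/CC/C(CO[Si](C)(C)C(C)(C)C)=C/COC(C)=O)OC1=O | intermediate
19 | (3aR,5Z,9E,11aS)-6-{[(tert-butyldimethylsilyl)oxy]methyl}-10-methyl-3-methylidene-3a,4,7,8,11,11a-hexahydrocyclodeca[b]furan-2(3H)-one | C=C1C(=O)O[C@H]2C/C(C)=C/CC/C(CO[Si](C)(C)C(C)(C)C)=C/C[C@H]12 | intermediate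
20 | (3aR,5Z,9E,11aS)-6-(hydroxymethyl)-10-methyl-3-methylidene-3a,4,7,8,11,11a-hexahydrocyclodeca[b]furan-2(3H)-one | C=C1C(=O)O[C@H]2C/C(C)=C/CC/C(CO)=C/C[C@H]12 | intermediate
21 | (2R)-3-bromo-2-hydroxy-2-methylpropanoic acid | OC(=O)[C@@](C)(O)CBr | starting material
22 | sodium (2S)-2-methyloxirane-2-carboxylate | [Na+].[O-]C(=O)[C@@]1(C)OC1 | intermediate (not isolated)
23 | (2R)-3-chloro-2-hydroxy-2-methylpropanoic acid | OC(=O)[C@@](C)(O)CCl | intermediate
24 | [(3aR,5Z,9E,11aS)-10-methyl-3-methylidene-2-oxo-2,3,3a,4,7,8,11,11a-octahydrocyclodeca[b]furan-6-yl]methyl (2R)-3-chloro-2-hydroxy-2-methylpropanoate | C=C1C(=O)O[C@H]2C/C(C)=C/CC/C(COC(=O)[C@@](C)(O)CCl)=C/C[C@H]12 | intermediate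
25 | [(3aR,5Z,9E,11aS)-10-(hydroxymethyl)-3-methylidene-2-oxo-2,3,3a,4,7,8,11,11a-octahydrocyclodeca[b]furan-6-yl]methyl (2R)-3-chloro-2-hydroxy-2-methylpropanoate | C=C1C(=O)O[C@H]2C/C(CO)=C\CC/C(COC(=O)[C@@](C)(O)CCl)=C/C[C@H]12 | target

## Step count and risks

Total step count: 15. Longest linear sequence: 11 steps (1 → 3 → 5 → 7 → 15 → 16 → 17 → 18 → 19 → 20 → 24 → 25; the branch from 8 is equally long).

Steps most likely to fail:

1. Step 11 (macrocyclisation). Risks are coupling through C13 (12-membered ring), cis ring fusion, and β-acyloxy elimination of the butenolide allyl unit on Pd. Fallback: invert the polarity of the same C6–C7 bond; it sets out from 15 and comes back at 19. PhSO2Na with Pd(PPh3)4 converts the allylic acetate of 15 into the C6 phenyl sulfone F1. Acryloyl chloride/Et3N gives the acrylate F2, and RCM gives the α-unsubstituted butenolide F3. Cs2CO3 in MeCN at high dilution triggers intramolecular Michael addition of the sulfonyl-stabilised C6 carbanion to C7 and gives the sulfonyl lactone F4. Na(Hg)/Na2HPO4/MeOH removes the sulfone to give the saturated lactone F5. LiHMDS then Eschenmoser's salt gives the Mannich base F6, and MeI then NaHCO3 eliminates the amine to give 19.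

2. Step 10 (reductive stannylation). The transient allylzinc may be protonated or may ring-open the butenolide by 1,4-elimination, and 18 is prone to protodestannylation. Fallback: bring the tin in with the acyl unit; it sets out from 15 and comes back at 18. DIC/DMAP esterification of 15 with 2-[(tributylstannyl)methyl]prop-2-enoic acid gives the stannyl acrylate F7, and RCM with Hoveyda–Grubbs II closes the butenolide to give 18 directly.

3. Step 15 (late SeO2 oxidation). Risks are attack at C9, C2 or C3, over-oxidation to the enal, or an unexpected olefin geometry. Fallback: oxidise C14 on the open chain before ring closure; it sets out from 17 and comes back at 25. SeO2/t-BuOOH on 17 gives the C14 allylic alcohol F8 with CH2OH trans to C2. PMB trichloroacetimidate/CSA gives the PMB ether F9, and Zn/Bu3SnCl gives the stannane F10. The Pd closure of step 11 then gives the 1(10)-cis macrocycle F11, HF·pyridine gives the C15 alcohol F12, and EDC/DMAP with 23 gives the ester F13. DDQ in CH2Cl2/pH 7 buffer removes the PMB group to give 25.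

## Further compounds

F1 | step 11 | (3S,5E,9Z)-9-{[(tert-butyldimethylsilyl)oxy]methyl}-5-methyl-11-(phenylsulfonyl)undeca-1,5,9-trien-3-ol | C=C[C@@H](O)C/C(C)=C/CC/C(CO[Si](C)(C)C(C)(C)C)=C/CS(=O)(=O)c1ccccc1
F2 | step 11 | (3S,5E,9Z)-9-{[(tert-butyldimethylsilyl)oxy]methyl}-5-methyl-11-(phenylsulfonyl)undeca-1,5,9-trien-3-yl prop-2-enoate | C=C[C@@H](OC(=O)C=C)C/C(C)=C/CC/C(CO[Si](C)(C)C(C)(C)C)=C/CS(=O)(=O)c1ccccc1
F3 | step 11 | (5S)-5-[(2E,6Z)-6-{[(tert-butyldimethylsilyl)oxy]methyl}-2-methyl-8-(phenylsulfonyl)octa-2,6-dien-1-yl]furan-2(5H)-one | O=C1C=C[C@H](C/C(C)=C/CC/C(CO[Si](C)(C)C(C)(C)C)=C/CS(=O)(=O)c2ccccc2)O1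
F4 | step 11 | 7,8-trans-fused 6-{[(tert-butyldimethylsilyl)oxy]methyl}-10-methyl-4-(phenylsulfonyl)-3a,4,7,8,11,11a-hexahydrocyclodeca[b]furan-2(3H)-one (sulfone epimers at C4 of the ring) | O=C1O[C@H]2C/C(C)=C/CC/C(CO[Si](C)(C)C(C)(C)C)=C/C(S(=O)(=O)c3ccccc3)[C@@H]2C1
F5 | step 11 | (3aR,5Z,9E,11aS)-6-{[(tert-butyldimethylsilyl)oxy]methyl}-10-methyl-3a,4,7,8,11,11a-hexahydrocyclodeca[b]furan-2(3H)-one | O=C1O[C@H]2C/C(C)=C/CC/C(CO[Si](C)(C)C(C)(C)C)=C/C[C@@H]2C1
F6 | step 11 | (3aR,5Z,9E,11aS)-6-{[(tert-butyldimethylsilyl)oxy]methyl}-3-[(dimethylamino)methyl]-10-methyl-3a,4,7,8,11,11a-hexahydrocyclodeca[b]furan-2(3H)-one (C3 epimers) | CN(C)CC1C(=O)O[C@H]2C/C(C)=C/CC/C(CO[Si](C)(C)C(C)(C)C)=C/C[C@H]12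
F7 | step 10 | (3S,5E,9Z)-11-acetoxy-9-{[(tert-butyldimethylsilyl)oxy]methyl}-5-methylundeca-1,5,9-trien-3-yl 2-[(tributylstannyl)methyl]prop-2-enoate | C=C[C@@H](OC(=O)C(=C)C[Sn](CCCC)(CCCC)CCCC)C/C(C)=C/CC/C(CO[Si](C)(C)C(C)(C)C)=C/COC(C)=O
F8 | step 15 | (2Z,6E)-8-[(2S)-4-(bromomethyl)-5-oxo-2,5-dihydrofuran-2-yl]-3-{[(tert-butyldimethylsilyl)oxy]methyl}-7-(hydroxymethyl)octa-2,6-dien-1-yl acetate | BrCC1=C[C@H](C/C(CO)=C\CC/C(CO[Si](C)(C)C(C)(C)C)=C/COC(C)=O)OC1=O
F9 | step 15 | (2Z,6E)-8-[(2S)-4-(bromomethyl)-5-oxo-2,5-dihydrofuran-2-yl]-3-{[(tert-butyldimethylsilyl)oxy]methyl}-7-{[(4-methoxybenzyl)oxy]methyl}octa-2,6-dien-1-yl acetate | BrCC1=C[C@H](C/C(COCc2ccc(OC)cc2)=C\CC/C(CO[Si](C)(C)C(C)(C)C)=C/COC(C)=O)OC1=O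
F10 | step 15 | (2Z,6E)-3-{[(tert-butyldimethylsilyl)oxy]methyl}-7-{[(4-methoxybenzyl)oxy]methyl}-8-{(2S)-5-oxo-4-[(tributylstannyl)methyl]-2,5-dihydrofuran-2-yl}octa-2,6-dien-1-yl acetate | CCCC[Sn](CCCC)(CCCC)CC1=C[C@H](C/C(COCc2ccc(OC)cc2)=C\CC/C(CO[Si](C)(C)C(C)(C)C)=C/COC(C)=O)OC1=O
F11 | step 15 | (3aR,5Z,9E,11aS)-6-{[(tert-butyldimethylsilyl)oxy]methyl}-10-{[(4-methoxybenzyl)oxy]methyl}-3-methylidene-3a,4,7,8,11,11a-hexahydrocyclodeca[b]furan-2(3H)-one | C=C1C(=O)O[C@H]2C/C(COCc3ccc(OC)cc3)=C\CC/C(CO[Si](C)(C)C(C)(C)C)=C/C[C@H]12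
F12 | step 15 | (3aR,5Z,9E,11aS)-6-(hydroxymethyl)-10-{[(4-methoxybenzyl)oxy]methyl}-3-methylidene-3a,4,7,8,11,11a-hexahydrocyclodeca[b]furan-2(3H)-one | C=C1C(=O)O[C@H]2C/C(COCc3ccc(OC)cc3)=C\CC/C(CO)=C/C[C@H]12
F13 | step 15 | [(3aR,5Z,9E,11aS)-10-{[(4-methoxybenzyl)oxy]methyl}-3-methylidene-2-oxo-2,3,3a,4,7,8,11,11a-octahydrocyclodeca[b]furan-6-yl]methyl (2R)-3-chloro-2-hydroxy-2-methylpropanoate | C=C1C(=O)O[C@H]2C/C(COCc3ccc(OC)cc3)=C\CC/C(COC(=O)[C@@](C)(O)CCl)=C/C[C@H]12
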